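**Assumption:** both enantiomers of but-3-en-2-ol and 4-hydroxyisoindoline-1,3-dione are taken as commercial. Backbone numbering: C1 = acyl carbon on N, C3 and C10 = O-bearing carbons, C4, C9 and C11 = methyl-bearing carbons, C12 = pyrrolyl ketone carbon.

## Retrosynthetic overview

1. Target ⇐ hydrogenation of a C6=C7 macrocyclic alkene ⇐ ring-closing metathesis; the 11-membered ring is formed last.
2. Metathesis diene ⇐ acid-catalysed mixed orthoamide formation between a tricyclic hemi-orthoamide (west half on 3-hydroxyphthalimide) and a β-hydroxy ketopyrrole (east half).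
3. Both halves ⇐ enantiomeric (S)- and (R)-2-methylhex-4-enoic acids, via β-keto ester, Felkin reduction (C3, C10) and Fráter–Seebach methylation (C11).
4. Key step: Ireland–Claisen rearrangement of (R)- and (S)-but-3-en-2-yl propanoate forms the C4–C5 and C8–C9 bonds and sets C4 and C9 by chirality transfer.
5. Ring order: isoindolinone (bought) → 1,3-oxazinan-4-one (step 8) → 11-membered ring (step 17).

## Route

Step 1
Reactants: 1 (R)-but-3-en-2-ol; 2 propanoyl chloride
Product: 3 (R)-but-3-en-2-yl propanoate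
Conditions: pyridine, DMAP (cat.), CH2Cl2, 0 °C to rt
Reagents that add atoms: none
Why: O-acylation (nucleophilic acyl substitution) of the allylic alcohol does not touch the bought C–O stereocentre.

Step 2
Reactants: 3 (R)-but-3-en-2-yl propanoate
Product: 7 (2S,4E)-2-methylhex-4-enoic acid, via lithium enolate 4 (not isolated), via silyl ketene acetal 5 (not isolated), via trimethylsilyl ester 6 (not isolated)
Conditions: LiN(i-Pr)2, THF, −78 °C; Me3SiCl, Et3N, −78 °C to 50 °C; 1 M NaOH, then HCl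
Reagents that add atoms: none
Why: Ireland–Claisen [3,3]-sigmatropic rearrangement; the (E)-silyl ketene acetal reacts through a chair with the carbinol methyl equatorial, forming C4–C5, the (E)-alkene and (S)-C4 by chirality transfer from the (R)-carbinol (er about 9:1 expected, limited by enolate geometry; the minor enantiomer is removed later as a diastereomer).

Step 3
Reactants: 7 (2S,4E)-2-methylhex-4-enoic acid; 8 3-(tert-butoxy)-3-oxopropanoic acid
Product: 11 tert-butyl (4S,6E)-4-methyl-3-oxooct-6-enoate, via acyl imidazolide 9 (not isolated), via acylmalonic half ester 10 (not isolated)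
Conditions: 1,1'-carbonyldiimidazole, THF, rt; then 8, MgCl2, Et3N, MeCN, rt; 1 M HCl
Reagents that add atoms: none
Why: Masamune–Brooks homologation (C-acylation of the magnesium malonate, then decarboxylation) adds C1–C2 and leaves the non-acidic C4 centre intact.

Step 4
Reactants: 11 tert-butyl (4S,6E)-4-methyl-3-oxooct-6-enoate
Product: 12 tert-butyl (3R,4S,6E)-3-hydroxy-4-methyloct-6-enoate
Conditions: LiBH(s-Bu)3, THF, −78 °C; H2O
Reagents that add atoms: none
Why: Felkin–Anh-controlled reduction; the bulky hydride attacks anti to the CH2 chain on C4 and gives the 3,4-anti (3R) alcohol (dr about 4:1 expected, epimers separable).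

Step 5
Reactants: 12 tert-butyl (3R,4S,6E)-3-hydroxy-4-methyloct-6-enoate
Product: 13 tert-butyldimethylsilyl (3R,4S,6E)-3-[(tert-butyldimethylsilyl)oxy]-4-methyloct-6-enoate
Conditions: t-BuMe2SiOTf (3 equiv), 2,6-lutidine, CH2Cl2, 0 °C to rt
Reagents that add atoms: tert-butyldimethylsilyl trifluoromethanesulfonate CC(C)(C)[Si](C)(C)OS(=O)(=O)C(F)(F)F
Why: The silyl triflate silylates the alcohol and converts the tert-butyl ester into the silyl ester with loss of isobutene (silylative ester cleavage), so protection and ester unmasking happen in one operation.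

Step 6
Reactants: 14 4-hydroxyisoindoline-1,3-dione
Product: 15 4-[(tert-butyldimethylsilyl)oxy]isoindoline-1,3-dione
Conditions: t-BuMe2SiCl, imidazole, DMF, rt
Reagents that add atoms: tert-butyl(chloro)dimethylsilane CC(C)(C)[Si](C)(C)Cl
Why: Silyl ether protection of the phenol (the imide N–H gives no stable silyl derivative) removes the competing O-acylation site.

Step 7
Reactants: 13 tert-butyldimethylsilyl (3R,4S,6E)-3-[(tert-butyldimethylsilyl)oxy]-4-methyloct-6-enoate; 15 4-[(tert-butyldimethylsilyl)oxy]isoindoline-1,3-dione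
Product: 17 4-[(tert-butyldimethylsilyl)oxy]-2-{(3R,4S,6E)-3-[(tert-butyldimethylsilyl)oxy]-4-methyloct-6-enoyl}isoindoline-1,3-dione, via acid chloride 16 (not isolated)
Conditions: (COCl)2, DMF (cat.), CH2Cl2, 0 °C to rt; then 15, Et3N, DMAP (cat.), 0 °C
Reagents that add atoms: none
Why: Wissner conversion of the silyl ester into the acid chloride under neutral conditions, then N-acylation of the imide; both silyl ethers survive.

Step 8
Reactants: 17 the bis-silylated N-acyl imide
Product: 19 (2R)-2-[(2S,4E)-hex-4-en-2-yl]-10,10b-dihydroxy-2,3-dihydro-10bH-[1,3]oxazino[2,3-a]isoindole-4,6-dione, via desilylated imide 18 (not isolated)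
Conditions: HF·pyridine, pyridine, THF, 0 °C to rt
Reagents that add atoms: none
Why: Desilylation frees both hydroxyls and the C3 hydroxyl adds 6-exo to the imide carbonyl next to the phenol, which is activated by the O–H···O=C hydrogen bond (ring–chain tautomerism); the new carbinol carbon stays epimerisable.

Step 9
Reactants: 20 (S)-but-3-en-2-ol; 2 propanoyl chloride
Product: 21 (S)-but-3-en-2-yl propanoate
Conditions: pyridine, DMAP (cat.), CH2Cl2, 0 °C to rt
Reagents that add atoms: none
Why: O-acylation as in step 1, on the enantiomeric alcohol.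

Step 10
Reactants: 21 (S)-but-3-en-2-yl propanoate
Product: 25 (2R,4E)-2-methylhex-4-enoic acid, via lithium enolate 22 (not isolated), via silyl ketene acetal 23 (not isolated), via trimethylsilyl ester 24 (not isolated)
Conditions: LiN(i-Pr)2, THF, −78 °C; Me3SiCl, Et3N, −78 °C to 50 °C; 1 M NaOH, then HCl
Reagents that add atoms: none
Why: Ireland–Claisen rearrangement, mirror image of step 2; it forms C8–C9 and sets (R)-C9 by chirality transfer from the (S)-carbinol.

Step 11
Reactants: 25 (2R,4E)-2-methylhex-4-enoic acid; 26 potassium 3-methoxy-3-oxopropanoate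
Product: 29 methyl (4R,6E)-4-methyl-3-oxooct-6-enoate, via acyl imidazolide 27 (not isolated), via acylmalonic half ester 28 (not isolated)
Conditions: 1,1'-carbonyldiimidazole, THF, rt; then 26, MgCl2, Et3N, MeCN, rt; 1 M HCl
Reagents that add atoms: none
Why: Masamune–Brooks homologation as in step 3 adds C11–C12.

Step 12
Reactants: 29 methyl (4R,6E)-4-methyl-3-oxooct-6-enoate
Product: 30 methyl (3S,4R,6E)-3-hydroxy-4-methyloct-6-enoate
Conditions: LiBH(s-Bu)3, THF, −78 °C; H2O
Reagents that add atoms: none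
Why: Felkin–Anh reduction as in step 4 gives the 9,10-anti alcohol (C10; dr about 4:1 expected, epimers separable).

Step 13
Reactants: 30 methyl (3S,4R,6E)-3-hydroxy-4-methyloct-6-enoate
Product: 32 methyl (2R,3R,4R,6E)-3-hydroxy-2,4-dimethyloct-6-enoate, via dilithio dianion 31 (not isolated)
Conditions: LiN(i-Pr)2 (2.2 equiv), THF, −78 to −20 °C; MeI, DMPU, −78 to −10 °C; H2O
Reagents that add atoms: iodomethane CI
Why: Fráter–Seebach alkylation; the chelated dianion is methylated on the face anti to the C10 substituent, giving (R)-C11 (10,11-anti, usually better than 10:1).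

Step 14
Reactants: 32 methyl (2R,3R,4R,6E)-3-hydroxy-2,4-dimethyloct-6-enoate
Product: 33 (2R,3R,4R,6E)-3-hydroxy-N-methoxy-N,2,4-trimethyloct-6-enamide
Conditions: MeNH(OMe)·HCl, i-PrMgCl, THF, −20 to 0 °C
Reagents that add atoms: N,O-dimethylhydroxylamine hydrochloride CNOC.Cl
Why: Weinreb aminolysis of the ester by the chloromagnesium amide; the hydroxyl is carried as its magnesium alkoxide and C11 is not epimerised.

Step 15
Reactants: 33 the Weinreb amide; 34 tert-butyl 1H-pyrrole-1-carboxylate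
Product: 37 (2R,3R,4R,6E)-3-hydroxy-2,4-dimethyl-1-(1H-pyrrol-2-yl)oct-6-en-1-one, via lithiated Boc-pyrrole 35 (not isolated), via Boc-protected ketone 36 (not isolated)
Conditions: 34 (3 equiv), LiN(i-Pr)2, THF, −78 °C; then 33, −78 to −30 °C; H2O; then K2CO3 (cat.), MeOH, 0 °C
Reagents that add atoms: none
Why: Directed C2-lithiation of N-Boc-pyrrole and Weinreb ketone synthesis (the chelated tetrahedral intermediate stops over-addition), then mild methanolysis of the labile N-Boc group of the 2-acylpyrrole.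

Step 16
Reactants: 19 the tricyclic hemi-orthoamide; 37 the east hydroxy ketone
Product: 38 (2R,10bS)-2-[(2S,4E)-hex-4-en-2-yl]-10-hydroxy-10b-{[(2R,3R,4R,6E)-2,4-dimethyl-1-oxo-1-(1H-pyrrol-2-yl)oct-6-en-3-yl]oxy}-2,3-dihydro-10bH-[1,3]oxazino[2,3-a]isoindole-4,6-dione
Conditions: 19 (1.3 equiv), CSA (0.2 equiv), 4 Å molecular sieves, CH2Cl2, rt
Reagents that add atoms: none
Why: Acid-catalysed mixed orthoamide (ketal) formation under thermodynamic control; only the carbon next to the phenol ionises readily (cation stabilised by the ortho-hydroxyaryl group), and the (10bS) epimer with the new alkoxy group axial (anomeric effect) and the C3 side chain equatorial is the expected sink.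

Step 17
Reactants: 38 the mixed orthoamide diene
Product: 39 the 6,7-didehydro macrocycle (target skeleton with a C6=C7 double bond, E/Z mixture)
Conditions: second-generation Grubbs catalyst RuCl2(=CHPh)(H2IMes)(PCy3) (10 mol %), toluene (1 mM), 80 °C
Reagents that add atoms: none
Why: Ring-closing olefin metathesis, driven by loss of but-2-ene, closes the 11-membered ring between the two chains held on the rigid orthoamide; phenol, pyrrole N–H and ketone are tolerated.

Step 18
Reactants: 39 the 6,7-didehydro macrocycle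
Product: 40 CNP0418824.1
Conditions: H2 (1 atm), RhCl(PPh3)3 (10 mol %), benzene–EtOH, rt
Reagents that add atoms: none
Why: Homogeneous hydrogenation reduces only the disubstituted ring alkene (no benzylic C–O hydrogenolysis, no reduction of the acylpyrrole), and both alkene isomers converge on the target.

## Compound list

1 | (R)-but-3-en-2-ol | C[C@@H](O)C=C | starting material
2 | propanoyl chloride | CCC(Cl)=O | starting material
3 | (R)-but-3-en-2-yl propanoate | CCC(=O)O[C@H](C)C=C | intermediate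
4 | lithium E(O)-enolate of 3 (methyl trans to OLi) | C/C=C(/O[Li])O[C@H](C)C=C | intermediate
5 | (E)-1-{[(2R)-but-3-en-2-yl]oxy}-1-(trimethylsilyloxy)prop-1-ene | C/C=C(/O[Si](C)(C)C)O[C@H](C)C=C | intermediate
6 | trimethylsilyl (2S,4E)-2-methylhex-4-enoate | C/C=C/C[C@H](C)C(=O)O[Si](C)(C)C | intermediate
7 | (2S,4E)-2-methylhex-4-enoic acid | C/C=C/C[C@H](C)C(O)=O | intermediate
8 | 3-(tert-butoxy)-3-oxopropanoic acid (mono-tert-butyl malonate) | CC(C)(C)OC(=O)CC(O)=O | starting material
9 | (2S,4E)-1-(1H-imidazol-1-yl)-2-methylhex-4-en-1-one | C/C=C/C[C@H](C)C(=O)n1ccnc1 | intermediate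
10 | (4S,6E)-2-(tert-butoxycarbonyl)-4-methyl-3-oxooct-6-enoic acid | C/C=C/C[C@H](C)C(=O)C(C(O)=O)C(=O)OC(C)(C)C | intermediate
11 | tert-butyl (4S,6E)-4-methyl-3-oxooct-6-enoate | C/C=C/C[C@H](C)C(=O)CC(=O)OC(C)(C)C | intermediate
12 | tert-butyl (3R,4S,6E)-3-hydroxy-4-methyloct-6-enoate | C/C=C/C[C@H](C)[C@H](O)CC(=O)OC(C)(C)C | intermediate
13 | tert-butyldimethylsilyl (3R,4S,6E)-3-[(tert-butyldimethylsilyl)oxy]-4-methyloct-6-enoate | C/C=C/C[C@H](C)[C@H](O[Si](C)(C)C(C)(C)C)CC(=O)O[Si](C)(C)C(C)(C)C | intermediate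
14 | 4-hydroxyisoindoline-1,3-dione (3-hydroxyphthalimide) | Oc1cccc2C(=O)NC(=O)c12 | starting material
15 | 4-[(tert-butyldimethylsilyl)oxy]isoindoline-1,3-dione | CC(C)(C)[Si](C)(C)Oc1cccc2C(=O)NC(=O)c12 | intermediate
16 | (3R,4S,6E)-3-[(tert-butyldimethylsilyl)oxy]-4-methyloct-6-enoyl chloride | C/C=C/C[C@H](C)[C@H](O[Si](C)(C)C(C)(C)C)CC(Cl)=O | intermediate
17 | 4-[(tert-butyldimethylsilyl)oxy]-2-{(3R,4S,6E)-3-[(tert-butyldimethylsilyl)oxy]-4-methyloct-6-enoyl}isoindoline-1,3-dione (acyl carbonyl on N; silyloxy group ortho to one imide carbonyl) | C/C=C/C[C@H](C)[C@H](O[Si](C)(C)C(C)(C)C)CC(=O)N1C(=O)c2cccc(O[Si](C)(C)C(C)(C)C)c2C1=O | intermediate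
18 | 4-hydroxy-2-[(3R,4S,6E)-3-hydroxy-4-methyloct-6-enoyl]isoindoline-1,3-dione | C/C=C/C[C@H](C)[C@H](O)CC(=O)N1C(=O)c2cccc(O)c2C1=O | intermediate
19 | (2R)-2-[(2S,4E)-hex-4-en-2-yl]-10,10b-dihydroxy-2,3-dihydro-10bH-[1,3]oxazino[2,3-a]isoindole-4,6-dione (10b epimers, in equilibrium with 18) | C/C=C/C[C@H](C)[C@H]1CC(=O)N2C(=O)c3cccc(O)c3C2(O)O1 | intermediate
20 | (S)-but-3-en-2-ol | C[C@H](O)C=C | starting material
21 | (S)-but-3-en-2-yl propanoate | CCC(=O)O[C@@H](C)C=C | intermediate
22 | lithium E(O)-enolate of 21 (methyl trans to OLi) | C/C=C(/O[Li])O[C@@H](C)C=C | intermediate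
23 | (E)-1-{[(2S)-but-3-en-2-yl]oxy}-1-(trimethylsilyloxy)prop-1-ene | C/C=C(/O[Si](C)(C)C)O[C@@H](C)C=C | intermediate
24 | trimethylsilyl (2R,4E)-2-methylhex-4-enoate | C/C=C/C[C@@H](C)C(=O)O[Si](C)(C)C | intermediate
25 | (2R,4E)-2-methylhex-4-enoic acid | C/C=C/C[C@@H](C)C(O)=O | intermediate
26 | potassium 3-methoxy-3-oxopropanoate (potassium methyl malonate) | COC(=O)CC(=O)[O-].[K+] | starting material
27 | (2R,4E)-1-(1H-imidazol-1-yl)-2-methylhex-4-en-1-one | C/C=C/C[C@@H](C)C(=O)n1ccnc1 | intermediate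
28 | (4R,6E)-2-(methoxycarbonyl)-4-methyl-3-oxooct-6-enoic acid | C/C=C/C[C@@H](C)C(=O)C(C(O)=O)C(=O)OC | intermediate
29 | methyl (4R,6E)-4-methyl-3-oxooct-6-enoate | C/C=C/C[C@@H](C)C(=O)CC(=O)OC | intermediate
30 | methyl (3S,4R,6E)-3-hydroxy-4-methyloct-6-enoate | C/C=C/C[C@@H](C)[C@@H](O)CC(=O)OC | intermediate
31 | dilithio dianion of 30 (lithium alkoxide and lithium ester enolate) | C/C=C/C[C@@H](C)[C@@H](O[Li])C=C(O[Li])OC | intermediate
32 | methyl (2R,3R,4R,6E)-3-hydroxy-2,4-dimethyloct-6-enoate | C/C=C/C[C@@H](C)[C@@H](O)[C@@H](C)C(=O)OC | intermediate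
33 | (2R,3R,4R,6E)-3-hydroxy-N-methoxy-N,2,4-trimethyloct-6-enamide | C/C=C/C[C@@H](C)[C@@H](O)[C@@H](C)C(=O)N(C)OC | intermediate
34 | tert-butyl 1H-pyrrole-1-carboxylate | CC(C)(C)OC(=O)n1cccc1 | starting material
35 | tert-butyl 2-lithio-1H-pyrrole-1-carboxylate | CC(C)(C)OC(=O)n1cccc1[Li] | intermediate
36 | tert-butyl 2-[(2R,3R,4R,6E)-3-hydroxy-2,4-dimethyloct-6-enoyl]-1H-pyrrole-1-carboxylate | C/C=C/C[C@@H](C)[C@@H](O)[C@@H](C)C(=O)c1cccn1C(=O)OC(C)(C)C | intermediate
37 | (2R,3R,4R,6E)-3-hydroxy-2,4-dimethyl-1-(1H-pyrrol-2-yl)oct-6-en-1-one | C/C=C/C[C@@H](C)[C@@H](O)[C@@H](C)C(=O)c1ccc[nH]1 | intermediate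
38 | (2R,10bS)-2-[(2S,4E)-hex-4-en-2-yl]-10-hydroxy-10b-{[(2R,3R,4R,6E)-2,4-dimethyl-1-oxo-1-(1H-pyrrol-2-yl)oct-6-en-3-yl]oxy}-2,3-dihydro-10bH-[1,3]oxazino[2,3-a]isoindole-4,6-dione | C/C=C/C[C@H](C)[C@H]2CC(=O)N3C(=O)c4cccc(O)c4[C@@]3(O[C@H]([C@H](C)C/C=C/C)[C@@H](C)C(=O)c1ccc[nH]1)O2 | intermediate
39 | 6,7-didehydro derivative of 40 (C6=C7 alkene in the 11-membered ring, E/Z mixture, all stereocentres as in 40) | C[C@@H]1CC=CC[C@H](C)[C@H]2CC(=O)N3C(=O)c4cccc(O)c4[C@@]3(O[C@H]1[C@@H](C)C(=O)c1ccc[nH]1)O2 | intermediate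
40 | CNP0418824.1 (3R,4S,9R,10R,11R, orthoamide carbon S in the backbone numbering above) | C[C@@H]1CCCC[C@H](C)[C@H]2CC(=O)N3C(=O)c4cccc(O)c4[C@@]3(O[C@H]1[C@@H](C)C(=O)c1ccc[nH]1)O2 | target

## Step count and risks

Total step count: 18. Longest linear sequence: 10 steps (steps 1, 2, 3, 4, 5, 7, 8, 16, 17, 18; the east branch, steps 9 to 15 then 16 to 18, is equally long).

Step 17 (ring-closing metathesis to the 11-membered ring) is the most likely to fail, through ring strain and competing oligomerisation of two internal olefins. The fallback closes the macrocycle at the orthoamide instead and sets out from 17 and 37. Cross-metathesis of the two with the second-generation Hoveyda–Grubbs catalyst RuCl2(=CH-C6H4-2-O-i-Pr)(H2IMes) gives the open-chain C6=C7 alkene F1. Hydrogenation over RhCl(PPh3)3 gives the saturated seco imide F2. HF·pyridine then gives the seco hemi-orthoamide F3, which still carries the free C10 hydroxyl. CSA with 4 Å molecular sieves at high dilution closes the ring by intramolecular orthoamide formation and comes back to the route at 40.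

Step 16 (intermolecular mixed orthoamide formation) is the second risk. The C10 alcohol is hindered, water must be removed, and acyl transfer from the imide or dehydration of the β-hydroxy ketone can compete. The regiochemistry and the 10b configuration also rest on thermodynamic arguments. The fallback replaces the dehydrative condensation by an exchange on a pre-formed orthoamide and sets out from 19. Methanol with CSA gives the 10b-methoxy orthoamide F4, which can be dried and purified. Transketalisation with 37 (PPTS, toluene, 5 Å molecular sieves, 60 °C, removal of methanol) then comes back to the route at 38.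

Step 4 (Felkin–Anh reduction; step 12 is its mirror image and shares the risk) is the third. The C4 centre differentiates only methyl from a CH2 chain, so the diastereoselectivity may be low. The fallback makes the step stereoconvergent and sets out from 11. Unselective reduction with NaBH4 in MeOH gives 12 together with the (3S,4S)-epimer F5, and the two are separated. F5 is inverted by Mitsunobu esterification (4-nitrobenzoic acid, PPh3, DIAD) to the (3R)-4-nitrobenzoate F6. Methanolysis with K2CO3 in MeOH comes back to the route at 12.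

## Further compounds

F1 | step 17 | 4-[(tert-butyldimethylsilyl)oxy]-2-{(3R,4S,9R,10R,11R)-3-[(tert-butyldimethylsilyl)oxy]-10-hydroxy-4,9,11-trimethyl-12-oxo-12-(1H-pyrrol-2-yl)dodec-6-enoyl}isoindoline-1,3-dione (E/Z mixture) | O=C(c1ccc[nH]1)[C@H](C)[C@H](O)[C@H](C)CC=CC[C@H](C)[C@H](O[Si](C)(C)C(C)(C)C)CC(=O)N1C(=O)c2cccc(O[Si](C)(C)C(C)(C)C)c2C1=O
F2 | step 17 | 4-[(tert-butyldimethylsilyl)oxy]-2-{(3R,4S,9R,10R,11R)-3-[(tert-butyldimethylsilyl)oxy]-10-hydroxy-4,9,11-trimethyl-12-oxo-12-(1H-pyrrol-2-yl)dodecanoyl}isoindoline-1,3-dione | O=C(c1ccc[nH]1)[C@H](C)[C@H](O)[C@H](C)CCCC[C@H](C)[C@H](O[Si](C)(C)C(C)(C)C)CC(=O)N1C(=O)c2cccc(O[Si](C)(C)C(C)(C)C)c2C1=O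
F3 | step 17 | (2R)-10,10b-dihydroxy-2-[(2S,7R,8R,9R)-8-hydroxy-7,9-dimethyl-10-oxo-10-(1H-pyrrol-2-yl)decan-2-yl]-2,3-dihydro-10bH-[1,3]oxazino[2,3-a]isoindole-4,6-dione | O=C(c1ccc[nH]1)[C@H](C)[C@H](O)[C@H](C)CCCC[C@H](C)[C@H]1CC(=O)N2C(=O)c3cccc(O)c3C2(O)O1
F4 | step 16 | (2R)-2-[(2S,4E)-hex-4-en-2-yl]-10-hydroxy-10b-methoxy-2,3-dihydro-10bH-[1,3]oxazino[2,3-a]isoindole-4,6-dione | C/C=C/C[C@H](C)[C@H]1CC(=O)N2C(=O)c3cccc(O)c3C2(OC)O1
F5 | step 4 | tert-butyl (3S,4S,6E)-3-hydroxy-4-methyloct-6-enoate | C/C=C/C[C@H](C)[C@@H](O)CC(=O)OC(C)(C)C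
F6 | step 4 | tert-butyl (3R,4S,6E)-4-methyl-3-[(4-nitrobenzoyl)oxy]oct-6-enoate | C/C=C/C[C@H](C)[C@H](OC(=O)c1ccc(cc1)[N+](=O)[O-])CC(=O)OC(C)(C)C
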